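Everything rests on building ring C instead of coupling it. Ring C carries the ring B oxygen on C1, the ring D oxygen on C4 and hydroxyls on C3 and C5, and this oxygen pattern is that of a folded triketide. C6, C1, C2 and C3 are drawn from a 3-(A–B aryloxy)but-2-enoate, C4 and C5 from a (D–E aryloxy)acetyl donor. In one pot the enoate dienolate is acylated at its γ-carbon (C5–C6), and more base then closes C3–C4 by a Claisen condensation that aromatises. The precursors are the (E)-enoate, methyl cis to the ester, and the aryloxyacetic N-methoxy-N-methylamide, each with its diaryl ether already made.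

Key step: step 8

Remark on lettering: rings run A to E from the 2,4,6-trioxygenated end to the 3,4,5-trioxygenated end. In rings B, C and D, C1 bears the oxygen towards ring A, and C4, flanked by oxygenated C3 and C5, bears the oxygen towards ring E. The target has no stereocentre, and the only stereo-element of the route is the (E)-alkene of the enoate.

Remark on ring B: the enol ether oxygen must be the flanked C4 oxygen of ring B. Arylating the flanked hydroxyl of a 4-hydroxy-3,5-dimethoxybenzaldehyde and then oxidising the formyl group frees the unflanked oxygen. That suits ring D but would turn ring B round. The A–B phenol is therefore assembled with its flanked oxygen masked as a benzyl ether and its unflanked carbon as the coupling site.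

Remark on the acyl donor: a simple alkyl aryloxyacetate would release, during the addition, a ketone more acidic than the enoate, and surplus amide base would enolise the ester itself. The N-methoxy-N-methylamide costs the same number of steps and keeps the ketone masked until the acyl donor is used up.

Assumption: every compound marked as starting material in the list is taken to be a catalogue item.

Step 1
Reactants: 1 4-bromo-2,6-dimethoxyphenol
Product: 2 2-(benzyloxy)-5-bromo-1,3-dimethoxybenzene
Conditions: BnBr, K2CO3, DMF, rt
Reagents that add atoms: benzyl bromide, BrCc1ccccc1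
Why: Williamson ether synthesis on an acidic phenol with a primary benzylic halide, which masks the flanked ring B oxygen with a group that survives copper catalysis and leaves by hydrogenolysis.

Step 2
Reactants: 2 2-(benzyloxy)-5-bromo-1,3-dimethoxybenzene, 3 2,4,6-trimethoxyphenol
Product: 4 2-(benzyloxy)-1,3-dimethoxy-5-(2,4,6-trimethoxyphenoxy)benzene
Conditions: CuI (10 mol %), picolinic acid (20 mol %), K3PO4, DMSO, 95 °C, Ar
Reagents that add atoms: none
Why: Ullmann-type diaryl ether coupling in which all the hindrance sits on the electron-rich phenoxide and the bromide has two free ortho positions, the pairing that picolinate-ligated monovalent copper is known to handle.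

Step 3
Reactants: 4 2-(benzyloxy)-1,3-dimethoxy-5-(2,4,6-trimethoxyphenoxy)benzene
Product: 5 2,6-dimethoxy-4-(2,4,6-trimethoxyphenoxy)phenol
Conditions: H2 (1 atm), Pd/C, EtOAc–MeOH, rt
Reagents that add atoms: none
Why: Catalytic hydrogenolysis cleaves only the benzylic C–O bond, since aryl methyl ethers and the diaryl ether are inert to H2 over Pd/C.

Step 4
Reactants: 5 2,6-dimethoxy-4-(2,4,6-trimethoxyphenoxy)phenol, 6 methyl but-2-ynoate
Product: 7 methyl (E)-3-[2,6-dimethoxy-4-(2,4,6-trimethoxyphenoxy)phenoxy]but-2-enoate
Conditions: K2CO3 (0.3 equiv), DMF, 70 °C, Ar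
Reagents that add atoms: none
Why: Oxa-Michael addition of the phenoxide to the β-carbon of the ynoate, in which reversible addition–elimination under base should funnel the enol ether to the thermodynamically preferred (E)-isomer with the aryloxy group trans and the methyl group cis to the ester, as is general for 3-alkoxy- and 3-aryloxycrotonates.

Step 5
Reactants: 8 syringaldehyde, 9 (3,4,5-trimethoxyphenyl)boronic acid
Product: 10 3,5-dimethoxy-4-(3,4,5-trimethoxyphenoxy)benzaldehyde
Conditions: Cu(OAc)2 (0.5 equiv), pyridine, 4 Å molecular sieves, CH2Cl2, O2 (1 atm), rt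
Reagents that add atoms: none
Why: Chan–Lam coupling, in which the electron-rich aryl group passes from boron to a divalent copper phenoxide and reductive elimination from trivalent copper forms the C–O bond at room temperature, conditions known to accept acidic di-ortho-substituted phenols and to spare a formyl group.

Step 6
Reactants: 10 3,5-dimethoxy-4-(3,4,5-trimethoxyphenoxy)benzaldehyde
Product: 12 3,5-dimethoxy-4-(3,4,5-trimethoxyphenoxy)phenol, via aryl formate 11 (not isolated)
Conditions: mCPBA, CH2Cl2, 0 °C → rt; then K2CO3 (cat.), MeOH, rt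
Reagents that add atoms: mCPBA (3-chloroperoxybenzoic acid), OOC(=O)c1cccc(Cl)c1
Why: Baeyer–Villiger (Dakin-type) oxidation in which the aryl group, made electron-rich by its para aryloxy substituent, migrates in preference to hydrogen as in 3,4,5-trialkoxybenzaldehydes, and methanolysis of the formate frees the unflanked ring D phenol.

Step 7
Reactants: 12 3,5-dimethoxy-4-(3,4,5-trimethoxyphenoxy)phenol, 13 2-chloro-N-methoxy-N-methylacetamide
Product: 14 2-[3,5-dimethoxy-4-(3,4,5-trimethoxyphenoxy)phenoxy]-N-methoxy-N-methylacetamide
Conditions: K2CO3, KI (cat.), MeCN, 60 °C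
Reagents that add atoms: none
Why: Williamson ether synthesis of an unhindered phenoxide with an activated α-halo amide, which installs C4 and C5 of ring C together with the acyl leaving group in one operation.

Step 8
Reactants: 7 methyl (E)-3-[2,6-dimethoxy-4-(2,4,6-trimethoxyphenoxy)phenoxy]but-2-enoate, 14 2-[3,5-dimethoxy-4-(3,4,5-trimethoxyphenoxy)phenoxy]-N-methoxy-N-methylacetamide
Product: 17 2-[3,5-dimethoxy-4-(3,4,5-trimethoxyphenoxy)phenoxy]-5-[2,6-dimethoxy-4-(2,4,6-trimethoxyphenoxy)phenoxy]benzene-1,3-diol, via lithium hemiaminal adduct 15 (not isolated), via acyclic keto enoate 16 (not isolated)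
Conditions: 7 (1.1 equiv), LDA (1.15 equiv), THF, −78 °C; 14, −78 → −40 °C; LDA (3 equiv), −78 °C → rt; 1 M HCl
Reagents that add atoms: none
Why: Proposed new method: LDA takes a γ-hydrogen from 7, and the dienolate, whose terminal CH2 is at once the vinylogous enolate carbon and the β-carbon of an enol ether, adds through that carbon to the amide carbonyl of 14 (C5–C6) to give the N,O-chelated lithium adduct 15, which keeps the ketone masked so that the dienolate is not quenched by a more acidic product. The second charge of LDA removes a C6 hydrogen, LiN(OMe)Me leaves to give the enolate of 16, a C4 hydrogen follows, and the dianion attacks the ester carbon C3 through C4, its last-formed and most reactive site (C3–C4), after which loss of methoxide and enolisation give the bis-phenoxide of aromatic ring C. Ring C closes in a 6-(enolendo)-exo-trig Claisen (Dieckmann-type) mode, which is possible because the (E)-enoate holds the chain and the ester cis on the C1–C2 double bond. The closest known reactions are the γ-acylation of lithium dienolates of 3-alkoxybut-2-enoates and 1,3-dioxin-4-ones by esters, acyl chlorides and N-methoxy-N-methylamides and the base-induced Claisen cyclisation of 3,5-dioxohexanoates to phloroglucinols, whereas the aryl enol ether and the telescoped sequence are new. No stereocentre survives, since the C5 centre of 15 is lost on collapse. The step needs γ- over α-acylation, which the β-aryloxy donor secures, and carbon over oxygen closure, which would end in a 2-pyranone and is countered by forming the dianion at −78 °C before warming, while the C1–O bond lies in the nodal plane of the dienolate π system and should therefore resist loss of aryloxide.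

Step 9
Reactants: 17 2-[3,5-dimethoxy-4-(3,4,5-trimethoxyphenoxy)phenoxy]-5-[2,6-dimethoxy-4-(2,4,6-trimethoxyphenoxy)phenoxy]benzene-1,3-diol
Product: 18 CNP0308003.0 (pentameric dodecahydroxy tetra-aryl ether)
Conditions: BBr3 (30 equiv), CH2Cl2, −78 °C → rt, Ar; then H2O, 0 °C
Reagents that add atoms: none
Why: Lewis acid-mediated aryl methyl ether cleavage, in which bromide attacks the methyl carbon of each BBr3-complexed methoxy group while the four diaryl ether oxygens offer no sp3 carbon and persist, so that hydrolysis of the aryl borates should free all twelve hydroxyls.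

Compound list
1 | 4-bromo-2,6-dimethoxyphenol | COc1cc(Br)cc(OC)c1O | starting material
2 | 2-(benzyloxy)-5-bromo-1,3-dimethoxybenzene | COc1cc(Br)cc(OC)c1OCc1ccccc1 | intermediate
3 | 2,4,6-trimethoxyphenol | COc1cc(OC)c(O)c(OC)c1 | starting material
4 | 2-(benzyloxy)-1,3-dimethoxy-5-(2,4,6-trimethoxyphenoxy)benzene (A–B benzyl ether) | COc1cc(OC)c(Oc2cc(OC)c(OCc3ccccc3)c(OC)c2)c(OC)c1 | intermediate
5 | 2,6-dimethoxy-4-(2,4,6-trimethoxyphenoxy)phenol (A–B phenol) | COc1cc(OC)c(Oc2cc(OC)c(O)c(OC)c2)c(OC)c1 | intermediate
6 | methyl but-2-ynoate | CC#CC(=O)OC | starting material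
7 | methyl (E)-3-[2,6-dimethoxy-4-(2,4,6-trimethoxyphenoxy)phenoxy]but-2-enoate | C/C(Oc1c(OC)cc(Oc2c(OC)cc(OC)cc2OC)cc1OC)=C\C(=O)OC | intermediate
8 | syringaldehyde (4-hydroxy-3,5-dimethoxybenzaldehyde) | COc1cc(C=O)cc(OC)c1O | starting material
9 | (3,4,5-trimethoxyphenyl)boronic acid | COc1cc(B(O)O)cc(OC)c1OC | starting material
10 | 3,5-dimethoxy-4-(3,4,5-trimethoxyphenoxy)benzaldehyde | COc1cc(Oc2c(OC)cc(C=O)cc2OC)cc(OC)c1OC | intermediate
11 | 3,5-dimethoxy-4-(3,4,5-trimethoxyphenoxy)phenyl formate (not isolated) | COc1cc(Oc2c(OC)cc(OC=O)cc2OC)cc(OC)c1OC | intermediate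
12 | 3,5-dimethoxy-4-(3,4,5-trimethoxyphenoxy)phenol (D–E phenol) | COc1cc(Oc2c(OC)cc(O)cc2OC)cc(OC)c1OC | intermediate
13 | 2-chloro-N-methoxy-N-methylacetamide | CON(C)C(=O)CCl | starting material
14 | 2-[3,5-dimethoxy-4-(3,4,5-trimethoxyphenoxy)phenoxy]-N-methoxy-N-methylacetamide | CON(C)C(=O)COc1cc(OC)c(Oc2cc(OC)c(OC)c(OC)c2)c(OC)c1 | intermediate
15 | lithium alkoxide of methyl (E)-6-(D–E aryloxy)-3-(A–B aryloxy)-5-hydroxy-5-[methoxy(methyl)amino]hex-2-enoate, racemic at the transient C5 centre (not isolated) | CON(C)C([O-])(COc1cc(OC)c(Oc2cc(OC)c(OC)c(OC)c2)c(OC)c1)C/C(Oc1c(OC)cc(Oc2c(OC)cc(OC)cc2OC)cc1OC)=C\C(=O)OC.[Li+] | intermediate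
16 | methyl (E)-6-[3,5-dimethoxy-4-(3,4,5-trimethoxyphenoxy)phenoxy]-3-[2,6-dimethoxy-4-(2,4,6-trimethoxyphenoxy)phenoxy]-5-oxohex-2-enoate, present as its lithium enolate and dianion (not isolated) | COc1cc(Oc2c(OC)cc(OCC(=O)C/C(Oc3c(OC)cc(Oc4c(OC)cc(OC)cc4OC)cc3OC)=C\C(=O)OC)cc2OC)cc(OC)c1OC | intermediate
17 | 2-[3,5-dimethoxy-4-(3,4,5-trimethoxyphenoxy)phenoxy]-5-[2,6-dimethoxy-4-(2,4,6-trimethoxyphenoxy)phenoxy]benzene-1,3-diol (pentamer, ten methyl ethers, free ring C hydroxyls) | COc1cc(OC)c(Oc2cc(OC)c(Oc3cc(O)c(Oc4cc(OC)c(Oc5cc(OC)c(OC)c(OC)c5)c(OC)c4)c(O)c3)c(OC)c2)c(OC)c1 | intermediate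
18 | CNP0308003.0, achiral pentamer with twelve free hydroxyls | Oc1cc(O)c(Oc2cc(O)c(Oc3cc(O)c(Oc4cc(O)c(Oc5cc(O)c(O)c(O)c5)c(O)c4)c(O)c3)c(O)c2)c(O)c1 | target

Total step count: 9. Longest linear sequence: 6 (steps 1, 2, 3, 4, 8, 9).

Steps most likely to fail

Step 8. Four processes could defeat it:
- acylation at the α-carbon of the dienolate
- proton transfer from the amide to the dienolate
- lactonisation through oxygen before the dianion is in place
- loss or exchange of the A–B aryloxide at the enol ether carbon

The fallback gives up ring construction, brings ring C in as a ready-made arene and uses only the couplings already in the route. It sets out from 5 and comes back at 18.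
- Phenol 5 is coupled with bromide 2 under the conditions of step 2 to give the benzyl-protected A–B–C trimer F1.
- Hydrogenolysis as in step 3 frees the A–B–C phenol F2.
- In parallel, 1 and 9 are joined by Chan–Lam coupling as in step 5, which leaves the C–Br bond untouched, to give the D–E bromide F3.
- Ullmann coupling of F2 with F3 should give the pentamer dodecamethyl ether F4.
- BBr3 as in step 9 then cleaves all twelve methyl ethers to 18.

Step 9. Partly cleaved borates may precipitate and stall the ether cleavage. The free polyphenol may also be lost to air oxidation during isolation. The fallback replaces direct isolation by capture, purification and release, sets out from 17 and comes back at 18.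
- The crude material from the BBr3 treatment is acetylated at once (Ac2O, pyridine) to the dodecaacetate F5.
- F5 should be stable to air, can be chromatographed on silica gel, and can be separated from under-cleaved material, which is returned to the cleavage.
- Acid-catalysed methanolysis (HCl in degassed MeOH, Ar) then releases 18 beside volatile by-products only.

Step 2. C–O bond formation at copper may be slow for the di-ortho-substituted phenoxide. Hydrodebromination of the bromide and oxidative decay of the very electron-rich phenol would then compete. The fallback reverses the polarity of the coupling, sets out from 8 and comes back at 4.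
- Syringaldehyde 8 is O-benzylated (BnBr, K2CO3, DMF) to 4-(benzyloxy)-3,5-dimethoxybenzaldehyde F6.
- Baeyer–Villiger oxidation with mCPBA gives 4-(benzyloxy)-3,5-dimethoxyphenyl formate F7.
- Methanolysis gives 4-(benzyloxy)-3,5-dimethoxyphenol F8.
- This unhindered phenol is coupled with commercial 2-iodo-1,3,5-trimethoxybenzene (COc1cc(OC)c(I)c(OC)c1; CuI, picolinic acid, K3PO4, DMSO, 100 °C) to give 4. The more readily activated C–I bond now offsets the hindrance.

Further compounds
F1 | step 8 | 2-(benzyloxy)-5-[2,6-dimethoxy-4-(2,4,6-trimethoxyphenoxy)phenoxy]-1,3-dimethoxybenzene | COc1cc(OC)c(Oc2cc(OC)c(Oc3cc(OC)c(OCc4ccccc4)c(OC)c3)c(OC)c2)c(OC)c1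
F2 | step 8 | 4-[2,6-dimethoxy-4-(2,4,6-trimethoxyphenoxy)phenoxy]-2,6-dimethoxyphenol | COc1cc(OC)c(Oc2cc(OC)c(Oc3cc(OC)c(O)c(OC)c3)c(OC)c2)c(OC)c1
F3 | step 8 | 5-bromo-1,3-dimethoxy-2-(3,4,5-trimethoxyphenoxy)benzene | COc1cc(Oc2c(OC)cc(Br)cc2OC)cc(OC)c1OC
F4 | step 8 | dodecamethyl ether of 18 | COc1cc(OC)c(Oc2cc(OC)c(Oc3cc(OC)c(Oc4cc(OC)c(Oc5cc(OC)c(OC)c(OC)c5)c(OC)c4)c(OC)c3)c(OC)c2)c(OC)c1
F5 | step 9 | dodecaacetate of 18 | CC(=O)Oc1cc(OC(C)=O)c(Oc2cc(OC(C)=O)c(Oc3cc(OC(C)=O)c(Oc4cc(OC(C)=O)c(Oc5cc(OC(C)=O)c(OC(C)=O)c(OC(C)=O)c5)c(OC(C)=O)c4)c(OC(C)=O)c3)c(OC(C)=O)c2)c(OC(C)=O)c1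
F6 | step 2 | 4-(benzyloxy)-3,5-dimethoxybenzaldehyde | COc1cc(C=O)cc(OC)c1OCc1ccccc1
F7 | step 2 | 4-(benzyloxy)-3,5-dimethoxyphenyl formate | COc1cc(OC=O)cc(OC)c1OCc1ccccc1
F8 | step 2 | 4-(benzyloxy)-3,5-dimethoxyphenol | COc1cc(O)cc(OC)c1OCc1ccccc1
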